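**Plan**
- Retrosynthesis: the three phenolic MOM ethers are removed last. Before that, one operation cuts the benzofuran C5–CH2 bond of the propyl tether and the C4–CH2 bond of the prenyl group, leading back to aryl iodide 6, alkyl bromide 17 and prenylboronate 18.
- Enabling feature: the prenyl-bearing C4 and the chain-bearing C5 of the benzofuran are neighbours, and the second neighbour of C4 is the quaternary fusion atom C3a. An iodide on C4 therefore has a single ortho C–H, that of C5, so one ortho alkylation followed by ipso coupling sets both substituents.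
- Benzofuran part: the fused furan–benzene system is bought as acid 1; iodination at C4 (para to the methoxy group), decarboxylation and a methyl-to-MOM exchange give 6. No ring is formed anywhere in the route.
- Resorcinol part: O-prenylation of 7 and an aromatic Claisen rearrangement place the 1,1-dimethylallyl group at C5; the aldehyde is then extended to the 3-bromopropyl chain of 17. The two halves and the prenyl group are joined in step 13, and the phenols are freed in step 14.
- Stereochemistry: the target has no stereocentre and no double bond with E/Z isomers; only regiochemistry has to be controlled (iodination at C4, Claisen shift to C5, allyl coupling at its CH2 end).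

Key step: step 13

Remark: 7-methoxy-1-benzofuran-2-carboxylic acid is taken as a catalogue compound (it is otherwise the cyclization–saponification product of o-vanillin and ethyl bromoacetate). Its 2-carboxyl group is kept through the iodination as a removable blocking and deactivating group for the furan ring.

**Route**

Step 1
Reactants: 1 7-methoxy-1-benzofuran-2-carboxylic acid
Product: 2 4-iodo-7-methoxy-1-benzofuran-2-carboxylic acid
Conditions: NIS, TFA, MeCN, rt
Reagents that add atoms: N-iodosuccinimide, O=C1CCC(=O)N1I
Why: Electrophilic aromatic iodination, in which the 2-carboxyl group blocks C2 and deactivates the furan ring so that the iodinating species attacks the benzene ring para to the 7-methoxy group (C4) in preference to the ortho position C6.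

Step 2
Reactants: 2 4-iodo-7-methoxy-1-benzofuran-2-carboxylic acid
Product: 3 4-iodo-7-methoxy-1-benzofuran
Conditions: Ag2CO3 (10 mol%), AcOH (5 mol%), DMSO, 120 °C
Reagents that add atoms: none
Why: Silver-catalysed protodecarboxylation of a heteroaromatic 2-carboxylic acid (silver carboxylate, loss of CO2, protonation of the 2-benzofuranylsilver species), under which an aryl iodide is not expected to react.

Step 3
Reactants: 3 4-iodo-7-methoxy-1-benzofuran
Product: 5 4-iodo-1-benzofuran-7-ol, via aryloxydibromoborane 4 (not isolated)
Conditions: BBr3, CH2Cl2, −78 to 0 °C; then H2O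
Reagents that add atoms: none
Why: Lewis-acid ether cleavage, in which BBr3 coordinates the methoxy oxygen, bromide removes the methyl group by SN2 and water hydrolyses the aryloxyborane 4, while the aryl iodide and the furan ring should be inert at low temperature.

Step 4
Reactants: 5 4-iodo-1-benzofuran-7-ol
Product: 6 4-iodo-7-(methoxymethoxy)-1-benzofuran
Conditions: MOMCl, K2CO3, acetone, rt
Reagents that add atoms: chloromethyl methyl ether, COCCl
Why: Williamson-type O-alkylation of the phenol with the reactive α-chloro ether gives a MOM ether that is stable to the carbonate base and palladium of the coupling and is removable by mild acid at the end.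

Step 5
Reactants: 7 2,4-dihydroxybenzaldehyde; 8 prenyl bromide (1-bromo-3-methylbut-2-ene)
Product: 9 2-hydroxy-4-[(3-methylbut-2-en-1-yl)oxy]benzaldehyde
Conditions: K2CO3 (1.1 equiv), acetone, rt
Reagents that add atoms: none
Why: Regioselective Williamson etherification, since the 2-hydroxyl is hydrogen-bonded to the formyl group and less nucleophilic, so one equivalent of base and bromide alkylates the 4-hydroxyl by SN2 at the primary allylic carbon.

Step 6
Reactants: 9 2-hydroxy-4-[(3-methylbut-2-en-1-yl)oxy]benzaldehyde
Product: 10 2-(methoxymethoxy)-4-[(3-methylbut-2-en-1-yl)oxy]benzaldehyde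
Conditions: MOMCl, K2CO3, acetone, reflux
Reagents that add atoms: chloromethyl methyl ether, COCCl
Why: O-alkylation of the chelated phenol, which removes the hydrogen-bonded chelate that would otherwise steer the coming rearrangement to C3 and adds bulk next to that position.

Step 7
Reactants: 10 2-(methoxymethoxy)-4-[(3-methylbut-2-en-1-yl)oxy]benzaldehyde
Product: 12 4-hydroxy-2-(methoxymethoxy)-5-(2-methylbut-3-en-2-yl)benzaldehyde, via cyclohexadienone 11 (not isolated)
Conditions: PhNEt2, 190 °C, sealed tube
Reagents that add atoms: none
Why: Aromatic Claisen rearrangement, in which the [3,3] shift bonds the dimethyl-substituted allyl terminus to an ortho carbon, the unflanked C5 being preferred over C3 (wedged between two oxygens) for this bulky bond formation, after which dienone 11 tautomerizes to the phenol.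

Step 8
Reactants: 12 4-hydroxy-2-(methoxymethoxy)-5-(2-methylbut-3-en-2-yl)benzaldehyde
Product: 13 2,4-bis(methoxymethoxy)-5-(2-methylbut-3-en-2-yl)benzaldehyde
Conditions: MOMCl, K2CO3, DMF, rt
Reagents that add atoms: chloromethyl methyl ether, COCCl
Why: O-alkylation of the phenol para to the formyl group, whose acidity and the small size of the electrophile should offset the hindrance of the neighbouring tertiary alkyl group.

Step 9
Reactants: 13 2,4-bis(methoxymethoxy)-5-(2-methylbut-3-en-2-yl)benzaldehyde
Product: 14 methyl (2E)-3-[2,4-bis(methoxymethoxy)-5-(2-methylbut-3-en-2-yl)phenyl]prop-2-enoate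
Conditions: Ph3P=CHCO2Me, toluene, 90 °C
Reagents that add atoms: methyl (triphenylphosphoranylidene)acetate, COC(=O)C=P(c1ccccc1)(c1ccccc1)c1ccccc1
Why: Wittig olefination with a stabilized ylide should give the (E)-cinnamate under neutral conditions that leave the acetals and the isolated vinyl group untouched.

Step 10
Reactants: 14 methyl (2E)-3-[2,4-bis(methoxymethoxy)-5-(2-methylbut-3-en-2-yl)phenyl]prop-2-enoate
Product: 15 methyl 3-[2,4-bis(methoxymethoxy)-5-(2-methylbut-3-en-2-yl)phenyl]propanoate
Conditions: Mg turnings, MeOH, rt
Reagents that add atoms: none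
Why: Dissolving-metal conjugate reduction, in which magnesium transfers electrons only to the aryl-conjugated enoate, so the isolated monosubstituted alkene of the dimethylallyl group is not reduced.

Step 11
Reactants: 15 methyl 3-[2,4-bis(methoxymethoxy)-5-(2-methylbut-3-en-2-yl)phenyl]propanoate
Product: 16 3-[2,4-bis(methoxymethoxy)-5-(2-methylbut-3-en-2-yl)phenyl]propan-1-ol
Conditions: LiAlH4, THF, 0 °C
Reagents that add atoms: none
Why: Hydride reduction of the ester to the primary alcohol, to which MOM ethers and the unactivated alkene are inert.

Step 12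
Reactants: 16 3-[2,4-bis(methoxymethoxy)-5-(2-methylbut-3-en-2-yl)phenyl]propan-1-ol
Product: 17 1-(3-bromopropyl)-2,4-bis(methoxymethoxy)-5-(2-methylbut-3-en-2-yl)benzene
Conditions: CBr4, PPh3, CH2Cl2, 0 °C
Reagents that add atoms: carbon tetrabromide, BrC(Br)(Br)Br
Why: Appel reaction, in which bromide displaces the alkoxyphosphonium group at the primary carbon under essentially neutral conditions that aryl MOM ethers tolerate.

Step 13
Reactants: 6 4-iodo-7-(methoxymethoxy)-1-benzofuran; 17 1-(3-bromopropyl)-2,4-bis(methoxymethoxy)-5-(2-methylbut-3-en-2-yl)benzene; 18 prenylboronic acid pinacol ester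
Product: 19 5-{3-[2,4-bis(methoxymethoxy)-5-(2-methylbut-3-en-2-yl)phenyl]propyl}-7-(methoxymethoxy)-4-(3-methylbut-2-en-1-yl)-1-benzofuran
Conditions: Pd(OAc)2 (10 mol%), P(2-furyl)3 (22 mol%), norbornene (3 equiv), Cs2CO3, MeCN/H2O (20:1), 85 °C; 17 (1.5 equiv); 18 (2.5 equiv) added slowly by syringe pump
Reagents that add atoms: none
Why: Proposed new method: Zerovalent palladium inserts into the carbon–iodine bond at C4 of 6, norbornene inserts into the aryl–palladium bond and the only free ortho C–H (C5, the other ortho atom being the fusion carbon C3a) is palladated to a five-membered palladacycle of divalent palladium, which adds the primary bromide 17 to reach tetravalent palladium and forms the C5–CH2 bond by reductive elimination. With both ortho positions then substituted, norbornene is expelled by β-carbon elimination and the 2,6-disubstituted arylpalladium halide is intercepted by 18: transmetalation is expected to deliver the allyl-transposed tertiary σ-allyl species, which shifts through the π-allyl form to the primary σ-prenyl isomer before reductive elimination makes the C4–CH2CH=CMe2 bond. The closest known reaction type is the Catellani ortho alkylation of aryl iodides with primary alkyl halides terminated by Suzuki–Miyaura coupling with aryl- and alkenylboron reagents, and ligand-controlled coupling of prenylboronates with simple aryl halides at the unsubstituted allyl terminus is also known; what is new is an allylboronate as the terminating partner. No ring is closed and no stereocentre is formed. The step needs alkylation before boron coupling (excess norbornene, slow addition of 18), bonding at the CH2 end of the allyl unit (favoured by the two ortho substituents, C3a and the new C5 chain, which disfavour a tertiary alkyl on palladium and a quaternary carbon at C4), and no Heck termination by the vinyl group of 17 (shielded by its quaternary neighbour).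

Step 14
Reactants: 19 5-{3-[2,4-bis(methoxymethoxy)-5-(2-methylbut-3-en-2-yl)phenyl]propyl}-7-(methoxymethoxy)-4-(3-methylbut-2-en-1-yl)-1-benzofuran
Product: 20 4-{3-[7-hydroxy-4-(3-methylbut-2-en-1-yl)-1-benzofuran-5-yl]propyl}-6-(2-methylbut-3-en-2-yl)benzene-1,3-diol
Conditions: HCl (about 1 M in MeOH), 0 °C to rt
Reagents that add atoms: none
Why: Acid-catalysed acetal methanolysis should free the three phenols, with dilute acid at or below room temperature chosen because the dimethylallyl group next to a phenol and the prenyl group can cyclize or add methanol under stronger acid.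

**Compound list**

1 | 7-methoxy-1-benzofuran-2-carboxylic acid | COc1cccc2cc(C(=O)O)oc12 | starting material
2 | 4-iodo-7-methoxy-1-benzofuran-2-carboxylic acid | COc1ccc(I)c2cc(C(=O)O)oc12 | intermediate
3 | 4-iodo-7-methoxy-1-benzofuran | COc1ccc(I)c2ccoc12 | intermediate
4 | dibromo[(4-iodo-1-benzofuran-7-yl)oxy]borane | BrB(Br)Oc1ccc(I)c2ccoc12 | intermediate (not isolated)
5 | 4-iodo-1-benzofuran-7-ol | Oc1ccc(I)c2ccoc12 | intermediate
6 | 4-iodo-7-(methoxymethoxy)-1-benzofuran | COCOc1ccc(I)c2ccoc12 | intermediate
7 | 2,4-dihydroxybenzaldehyde | O=Cc1ccc(O)cc1O | starting material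
8 | prenyl bromide (1-bromo-3-methylbut-2-ene) | CC(C)=CCBr | starting material
9 | 2-hydroxy-4-[(3-methylbut-2-en-1-yl)oxy]benzaldehyde | CC(C)=CCOc1ccc(C=O)c(O)c1 | intermediate
10 | 2-(methoxymethoxy)-4-[(3-methylbut-2-en-1-yl)oxy]benzaldehyde | CC(C)=CCOc1ccc(C=O)c(OCOC)c1 | intermediate
11 | 6-(methoxymethoxy)-3-(2-methylbut-3-en-2-yl)-4-oxocyclohexa-1,5-diene-1-carbaldehyde (racemic) | O=CC1=CC(C(C)(C)C=C)C(=O)C=C1OCOC | intermediate (not isolated)
12 | 4-hydroxy-2-(methoxymethoxy)-5-(2-methylbut-3-en-2-yl)benzaldehyde | C=CC(C)(C)c1cc(C=O)c(OCOC)cc1O | intermediate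
13 | 2,4-bis(methoxymethoxy)-5-(2-methylbut-3-en-2-yl)benzaldehyde | C=CC(C)(C)c1cc(C=O)c(OCOC)cc1OCOC | intermediate
14 | methyl (2E)-3-[2,4-bis(methoxymethoxy)-5-(2-methylbut-3-en-2-yl)phenyl]prop-2-enoate | C=CC(C)(C)c1cc(/C=C/C(=O)OC)c(OCOC)cc1OCOC | intermediate
15 | methyl 3-[2,4-bis(methoxymethoxy)-5-(2-methylbut-3-en-2-yl)phenyl]propanoate | C=CC(C)(C)c1cc(CCC(=O)OC)c(OCOC)cc1OCOC | intermediate
16 | 3-[2,4-bis(methoxymethoxy)-5-(2-methylbut-3-en-2-yl)phenyl]propan-1-ol | C=CC(C)(C)c1cc(CCCO)c(OCOC)cc1OCOC | intermediate
17 | 1-(3-bromopropyl)-2,4-bis(methoxymethoxy)-5-(2-methylbut-3-en-2-yl)benzene | C=CC(C)(C)c1cc(CCCBr)c(OCOC)cc1OCOC | intermediate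
18 | prenylboronic acid pinacol ester (4,4,5,5-tetramethyl-2-(3-methylbut-2-en-1-yl)-1,3,2-dioxaborolane) | CC(C)=CCB1OC(C)(C)C(C)(C)O1 | starting material
19 | 5-{3-[2,4-bis(methoxymethoxy)-5-(2-methylbut-3-en-2-yl)phenyl]propyl}-7-(methoxymethoxy)-4-(3-methylbut-2-en-1-yl)-1-benzofuran | C=CC(C)(C)c1cc(CCCc2cc(OCOC)c3occc3c2CC=C(C)C)c(OCOC)cc1OCOC | intermediate
20 | 4-{3-[7-hydroxy-4-(3-methylbut-2-en-1-yl)-1-benzofuran-5-yl]propyl}-6-(2-methylbut-3-en-2-yl)benzene-1,3-diol | C=CC(C)(C)c1cc(CCCc2cc(O)c3occc3c2CC=C(C)C)c(O)cc1O | target

**Step count**

Total: 14 steps. Longest linear sequence: 10 steps (steps 5 to 14, from 7). The benzofuran branch (steps 1 to 4) joins at step 13.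

**Steps most likely to fail**

Step 13. The boronate may couple with the arylpalladium iodide before ortho alkylation, leaving C5 unsubstituted. The allyl unit may bond through its dimethyl-bearing end, giving a 1,1-dimethylallyl group at C4. The boronate may be lost by protodeboronation, or the benzofuran C2–H may be arylated. In that case the same two bonds would be made with known chemistry, setting out from 6 and 17 and returning at 19. A Catellani ortho alkylation with Suzuki–Miyaura termination by an alkenylboron partner, (E)-2-ethoxyvinylboronic acid pinacol ester (Pd(OAc)2, P(2-furyl)3, norbornene, Cs2CO3, MeCN/H2O), should give the enol ether 5-{3-[2,4-bis(methoxymethoxy)-5-(2-methylbut-3-en-2-yl)phenyl]propyl}-4-[(E)-2-ethoxyethenyl]-7-(methoxymethoxy)-1-benzofuran F1. Brief treatment with cold dilute aqueous HCl in THF, under which aryl MOM ethers should persist, would hydrolyse the enol ether to 2-[5-{3-[2,4-bis(methoxymethoxy)-5-(2-methylbut-3-en-2-yl)phenyl]propyl}-7-(methoxymethoxy)-1-benzofuran-4-yl]acetaldehyde F2. Wittig olefination with isopropylidenetriphenylphosphorane (from isopropyltriphenylphosphonium iodide and n-BuLi, THF, −78 °C to rt) would then complete the prenyl group and give 19.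

Step 7. The allyl unit may migrate to C3 instead of C5, the prenyl ether may fragment at the temperature needed, or the product may rearrange further or cyclize through its free phenol. The fallback drops the sigmatropic route and installs the group by cross-coupling, setting out from 7 and returning at 13. Bromination of 7 (Br2, AcOH) para to the 4-hydroxyl gives 5-bromo-2,4-dihydroxybenzaldehyde F3. Double protection (MOMCl, K2CO3, DMF) gives 5-bromo-2,4-bis(methoxymethoxy)benzaldehyde F4. A Suzuki–Miyaura coupling of F4 with 18 under ligand control for bonding at the substituted allyl terminus (Pd(OAc)2, a bulky dialkylbiarylphosphine selected for branched selectivity, K3PO4, aqueous THF) would then deliver 13 with the position of the dimethylallyl group fixed by the bromide.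

Step 14. Under protic acid the freed phenol may add across the neighbouring dimethylallyl double bond, methanol may add to the prenyl group, or the electron-rich benzofuran may degrade before all three acetals are cleaved. The fallback replaces hydrolysis by a buffered, non-protic exchange of the acetals for silyl ethers, setting out from 19 and returning at 20. TMSOTf and 2,2′-bipyridyl in MeCN at 0 °C should convert the aryl MOM ethers into 5-{3-[5-(2-methylbut-3-en-2-yl)-2,4-bis(trimethylsilyloxy)phenyl]propyl}-4-(3-methylbut-2-en-1-yl)-7-(trimethylsilyloxy)-1-benzofuran F5. Addition of water would then cleave the labile aryl silyl ethers at neutral pH to give 20.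

**Further compounds**

F1 | step 13 | 5-{3-[2,4-bis(methoxymethoxy)-5-(2-methylbut-3-en-2-yl)phenyl]propyl}-4-[(E)-2-ethoxyethenyl]-7-(methoxymethoxy)-1-benzofuran | CCO/C=C/c1c(CCCc2cc(C(C)(C)C=C)c(OCOC)cc2OCOC)cc(OCOC)c2occc12
F2 | step 13 | 2-[5-{3-[2,4-bis(methoxymethoxy)-5-(2-methylbut-3-en-2-yl)phenyl]propyl}-7-(methoxymethoxy)-1-benzofuran-4-yl]acetaldehyde | O=CCc1c(CCCc2cc(C(C)(C)C=C)c(OCOC)cc2OCOC)cc(OCOC)c2occc12
F3 | step 7 | 5-bromo-2,4-dihydroxybenzaldehyde | O=Cc1cc(Br)c(O)cc1O
F4 | step 7 | 5-bromo-2,4-bis(methoxymethoxy)benzaldehyde | O=Cc1cc(Br)c(OCOC)cc1OCOC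
F5 | step 14 | 5-{3-[5-(2-methylbut-3-en-2-yl)-2,4-bis(trimethylsilyloxy)phenyl]propyl}-4-(3-methylbut-2-en-1-yl)-7-(trimethylsilyloxy)-1-benzofuran | C=CC(C)(C)c1cc(CCCc2cc(O[Si](C)(C)C)c3occc3c2CC=C(C)C)c(O[Si](C)(C)C)cc1O[Si](C)(C)C
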